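The constants belong to no real substance, and the outcome is calculated.

Two questions are put to these four flasks: how much target each holds at the end, and what course that row takes.

| setting | maple | elm | birch | cedar |
|---|---|---|---|---|
| substrate | 1.8 M | 1.8 M | 1.8 M | 1.8 M |
| free catalyst | 3.0 mM | 10 mM | 30 mM | 100 mM |
| time | 10 h | 10 h | 10 h | 10 h |

    substrate + free catalyst ⇌ catalyst intermediate (K1 = 0.73 M⁻¹, k1 = 13 M⁻¹ h⁻¹)
    catalyst intermediate ⇌ free catalyst + target (K2 = 2.2 M, k2 = 1.0 h⁻¹)

* [target] at the end for maple, elm, birch, cedar, in this order
* the course of these numbers from the first flask to the last (rises all the way / falls, then rises / rises, then falls / falls all the way / hardly changes)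

- "hardly changes" means that all values lie within two and a half points (for a concentration: within two and a half percent of the largest)
- run time (maple): 10 h

**How much of the catalyst is at work at any moment?** With substrate at its charge, free catalyst is taken up at 23.4 h⁻¹, and the catalyst intermediate leaves at 17.8 h⁻¹ backwards and 1.0 h⁻¹ forwards. Taking up and leaving come into balance within about 1.42 min, which is far shorter than the run of 10 h. So I divide one rate by the others and time drops out. This gives 55.4 %: the bound share, the uptake rate divided by the sum of the uptake rate and both leaving rates.

**And the target?** Target comes out of the catalyst intermediate, so the charged catalyst turns over on average at 0.554 h⁻¹. At the start, the forward step out of the intermediate is the rate-limiting step. For maple, the charge times this turnover times the run gives 0.0166 M. That is hardly any of the substrate, so in maple the uptake rate stays close to its starting value.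

**Where does that straight line bend?** Look at cedar, where it gives 0.554 M. That is 30.8 % of the substrate charged, so for cedar I no longer hold substrate at its charge. Step 1 and step 2 together also set a ceiling, with the catalyst's own hold neglected, of 1.11 M, and the cedar line stands at half of it.

**What do you commit to?** I let the target approach that ceiling exponentially, starting along the straight line. Cedar then comes to 0.436 M, less than the straight line. Birch comes to 0.154 M, so cedar still stands above birch, and I say the row rises.

The forecast gives 0.0165 M, 0.054 M, 0.155 M and 0.44 M, with the course rises all the way. It speaks of “a little over half the catalyst bound”. For cedar my reckoning gives 0.436 M against its 0.44 M.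

The simulation gives 0.0165 M, 0.0543 M, 0.157 M and 0.455 M: rises all the way. In cedar after 10.0 h, substrate is down to 72.1 % of its charge. The bound share, 55.4 % with substrate at its charge, comes to 47.3 % when reckoned again with that substrate and with the target's way back left out, and the catalyst intermediate in cedar stands at 47.6 % of the catalyst charged.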